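**Plan**

- Retrosynthesis: all hydroxyls but one are masked as alkyl ethers. Ring E is cut at E2–E3 and E1–E6, leading back to an ethynyl ether on the ring D C2 oxygen and a 3,4-dialkoxycyclobutenone. The aryl–oxygen bonds D1–O, C1–O and B1–O are then cut in turn.
- Forward: rings A, B, C and D are joined one after another, each by an Ullmann-type coupling of the growing phenol with a bromobenzaldehyde and Baeyer–Villiger conversion of the formyl group into the next phenol. Ring E arises last, by benzannulation on the ring D oxygen.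
- Enabling feature: in ring E the ether carbon E1 lies between two C–H carbons (E2, E6) and E3–E5 carry oxygen, the pattern a vinylketene/ynol ether benzannulation delivers. The oxygen on D2 is wedged between the oxygenated carbons D1 and D3, so it is better bonded to a slim sp carbon than to a preformed arene.
- Stereochemistry: the target has no stereocentre; the racemic C4 of the cyclobutenone and the alkene geometry of the dichlorovinyl ether disappear on the way.

Key step: step 11

Remark: rings are lettered A to E from the 2,4,6-trihydroxyphenoxy end; A1–O–B1, B2–O–C1, C4–O–D1 and D2–O–E1 are the four ether links, and B3–B5, C3/C5, D3–D5 and E3–E5 carry the remaining oxygens.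
Remark: C4 of the cyclobutenone carries methoxy, so that the last step releases only methyl and ethyl bromide and no benzylic cation that could alkylate the electron-rich polyphenol.

**Route**

Step 1
Reactants: 1 5-bromo-1,2,3-trimethoxybenzene
Product: 3 6-bromo-2,3,4-trimethoxybenzaldehyde, via α-chloro ether 2 (not isolated)
Conditions: Cl2CHOMe (1.5 equiv), TiCl4 (2 equiv), CH2Cl2, 0 °C; then ice water
Reagents that add atoms: dichloromethyl methyl ether, COC(Cl)Cl; water, O
Why: Rieche formylation: the TiCl4-activated dichloromethyl ether can only attack the two equivalent free positions of 1 (ortho to bromine and to one methoxy group, para to another), so one aldehyde should form after hydrolysis of α-chloro ether 2.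

Step 2
Reactants: 3 6-bromo-2,3,4-trimethoxybenzaldehyde; 4 2,4,6-trimethoxyphenol
Product: 5 A–B aldehyde 2,3,4-trimethoxy-6-(2,4,6-trimethoxyphenoxy)benzaldehyde
Conditions: CuI (10 mol %), picolinic acid (20 mol %), K3PO4 (2 equiv), DMSO, 90 °C, argon
Reagents that add atoms: none
Why: Ullmann-type C–O coupling with the CuI/picolinic acid system, which is established for 2,6-disubstituted phenols and ortho-substituted aryl bromides; the ortho formyl group of 3 further activates the C–Br carbon and becomes the handle for the next oxygen.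

Step 3
Reactants: 5 A–B aldehyde
Product: 7 A–B phenol 2,3,4-trimethoxy-6-(2,4,6-trimethoxyphenoxy)phenol, via aryl formate 6 (not isolated)
Conditions: mCPBA (1.2 equiv), CH2Cl2, 0 °C to rt; then MeOH, HCl (cat.), rt
Reagents that add atoms: mCPBA (3-chloroperoxybenzoic acid), OOC(=O)c1cccc(Cl)c1
Why: Baeyer–Villiger oxidation: the aryl group, made electron-rich by two ortho oxygens and a para methoxy group, migrates in preference to hydride, and the labile aryl formate 6 is cleaved by acid-catalysed methanolysis to the phenol that sits between the aryloxy and methoxy groups.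

Step 4
Reactants: 7 A–B phenol; 8 4-bromo-2,6-dimethoxybenzaldehyde
Product: 9 A–B–C aldehyde 2,6-dimethoxy-4-[2,3,4-trimethoxy-6-(2,4,6-trimethoxyphenoxy)phenoxy]benzaldehyde
Conditions: CuI (10 mol %), picolinic acid (20 mol %), K3PO4 (2 equiv), DMSO, 90 °C, argon
Reagents that add atoms: none
Why: Ullmann-type coupling again: the crowded phenoxide of 7 meets a bromide carbon that has hydrogens on both sides and a para formyl group, the easy direction for this hindered C–O bond.

Step 5
Reactants: 9 A–B–C aldehyde
Product: 11 A–B–C phenol 2,6-dimethoxy-4-[2,3,4-trimethoxy-6-(2,4,6-trimethoxyphenoxy)phenoxy]phenol, via aryl formate 10 (not isolated)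
Conditions: mCPBA (1.2 equiv), CH2Cl2, 0 °C to rt; then MeOH, HCl (cat.), rt
Reagents that add atoms: mCPBA (3-chloroperoxybenzoic acid), OOC(=O)c1cccc(Cl)c1
Why: Baeyer–Villiger oxidation of a 2,6-dimethoxybenzaldehyde, a reliable aryl-migration case, followed by methanolysis of formate 10, should give the syringol-type phenol of ring C.

Step 6
Reactants: 11 A–B–C phenol; 3 6-bromo-2,3,4-trimethoxybenzaldehyde
Product: 12 A–B–C–D aldehyde 6-{2,6-dimethoxy-4-[2,3,4-trimethoxy-6-(2,4,6-trimethoxyphenoxy)phenoxy]phenoxy}-2,3,4-trimethoxybenzaldehyde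
Conditions: CuI (10 mol %), picolinic acid (20 mol %), K3PO4 (2 equiv), DMSO, 90 °C, argon
Reagents that add atoms: none
Why: Ullmann-type coupling as in step 2, now with the 2,6-dimethoxyphenoxide of ring C as nucleophile, joins C4–O of ring C to C1 of ring D and places the formyl group on C2 of ring D.

Step 7
Reactants: 12 A–B–C–D aldehyde
Product: 14 A–B–C–D phenol 6-{2,6-dimethoxy-4-[2,3,4-trimethoxy-6-(2,4,6-trimethoxyphenoxy)phenoxy]phenoxy}-2,3,4-trimethoxyphenol, via aryl formate 13 (not isolated)
Conditions: mCPBA (1.2 equiv), CH2Cl2, 0 °C to rt; then MeOH, HCl (cat.), rt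
Reagents that add atoms: mCPBA (3-chloroperoxybenzoic acid), OOC(=O)c1cccc(Cl)c1
Why: Baeyer–Villiger oxidation and methanolysis as in step 3 should turn the ring D formyl group into the C2 hydroxyl flanked by the C1 aryloxy and C3 methoxy groups.

Step 8
Reactants: 14 A–B–C–D phenol; 15 trichloroethylene
Product: 17 (E)-1,2-dichlorovinyl ether of the A–B–C–D phenol (on the ring D C2 oxygen), via dichloroacetylene 16 (not isolated)
Conditions: trichloroethylene (1.5 equiv), K2CO3 (2 equiv), DMF, 70 °C
Reagents that add atoms: none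
Why: Base-mediated addition of a phenoxide to dichloroacetylene generated in situ from trichloroethylene, a known route to aryl 1,2-dichlorovinyl ethers; the electrophile is a linear sp carbon, so the two ortho substituents of the ring D phenol should not slow it, and anti addition gives the E alkene.

Step 9
Reactants: 17 (E)-1,2-dichlorovinyl ether
Product: 20 ethynyl ether of the A–B–C–D phenol (ArO–C≡C–H on the ring D C2 oxygen), via chloroethynyl ether 18 (not isolated), via lithium acetylide 19 (not isolated)
Conditions: n-BuLi (2.5 equiv), THF, −78 to −40 °C; then H2O, −78 °C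
Reagents that add atoms: none
Why: Elimination and chlorine–lithium exchange: n-BuLi removes the vinylic proton, chloride leaves to give chloroalkyne 18, a second equivalent exchanges chlorine for lithium to acetylide 19, and protonation gives the terminal aryl ynol ether, the known fate of aryl 1,2-dichlorovinyl ethers; at −78 °C ring lithiation of the methoxyarenes should not compete.

Step 10
Reactants: 21 methoxyacetyl chloride; 22 ethoxyacetylene
Product: 24 racemic 3-ethoxy-4-methoxycyclobut-2-en-1-one, via methoxyketene 23 (not isolated)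
Conditions: Et3N (1.2 equiv), ethoxyacetylene (2 equiv), Et2O, 0 °C to rt, slow addition of 21
Reagents that add atoms: none
Why: Ketene–alkyne (2+2) cycloaddition: methoxyketene 23 formed by dehydrochlorination is trapped by the electron-rich alkyne, the ketene carbonyl carbon bonding to the terminal alkyne carbon as in the known synthesis of 3-ethoxycyclobutenones; C4 is formed racemic and is erased in step 11.

Step 11
Reactants: 20 ethynyl ether of the A–B–C–D phenol; 24 racemic 3-ethoxy-4-methoxycyclobut-2-en-1-one
Product: 29 pentamer with ring E as 3-hydroxy-4-methoxy-5-ethoxyphenyl ether (rings A to D as methyl ethers), via vinylketene 25 (not isolated), via vinylcyclobutenone 26 (not isolated), via dienylketene 27 (not isolated), via cyclohexadienone 28 (not isolated)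
Conditions: 24 (2 equiv), toluene, 80 °C then 110 °C, sealed tube, argon
Reagents that add atoms: none
Why: Proposed new method: heating opens 24 by 4π electrocyclic ring opening (methoxy turning outward) to vinylketene 25, whose electrophilic ketene carbon is attacked by the oxygen-activated terminal carbon of ynol ether 20, so that a (2+2) cycloaddition makes the E2–E3 and E1–E6 bonds and gives vinylcyclobutenone 26, which opens in a second 4π step to dienylketene 27. Ring E is then closed by a thermal disrotatory 6π electrocyclisation of 27 (ketene carbon E3 onto the methoxy-bearing carbon E4), and dienone 28 tautomerises to phenol 29. The closest known reaction is the Danheiser benzannulation of cyclobutenones with alkoxy- and siloxyacetylenes; an aryl ethynyl ether as the ketenophile and a 3,4-dialkoxycyclobutenone as the vinylketene source have not been paired. No stereocentre is formed, since the racemic sp3 carbons of 24, 26 and 28 all end as arene carbons. The step needs one regiochemistry in the (2+2) event, ketene carbonyl carbon to the unsubstituted alkyne carbon, and the polarisation of the ynol ether by its oxygen secures it, placing the aryloxy carbon E1 between the C–H carbons E2 and E6 and meta to the new hydroxyl. The crowded ring D oxygen never has to attack an arene carbon, because ring E is assembled around the sp carbon it already carries.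

Step 12
Reactants: 29 pentamer with twelve methyl ethers, one ethyl ether and one free phenol
Product: 30 target CNP0273977.0 (fourteen free hydroxyls)
Conditions: BBr3 (30 equiv), CH2Cl2, −78 °C to rt, argon; then H2O, 0 °C
Reagents that add atoms: none
Why: Lewis acid dealkylation: BBr3 coordinates each alkyl aryl ether oxygen and bromide removes methyl or ethyl by SN2 attack, whereas the diaryl ether oxygens offer no sp3 carbon and stay intact; hydrolysis of the aryl borates should release the fourteen hydroxyls.

**Compound list**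

1 | 5-bromo-1,2,3-trimethoxybenzene | COc1cc(Br)cc(OC)c1OC | starting material
2 | 1-bromo-2-[chloro(methoxy)methyl]-3,4,5-trimethoxybenzene (racemic, not isolated) | COC(Cl)c1c(Br)cc(OC)c(OC)c1OC | intermediate
3 | 6-bromo-2,3,4-trimethoxybenzaldehyde | O=Cc1c(Br)cc(OC)c(OC)c1OC | intermediate
4 | 2,4,6-trimethoxyphenol | COc1cc(OC)c(O)c(OC)c1 | starting material
5 | 2,3,4-trimethoxy-6-(2,4,6-trimethoxyphenoxy)benzaldehyde (A–B aldehyde) | COc1cc(OC)c(Oc2cc(OC)c(OC)c(OC)c2C=O)c(OC)c1 | intermediate
6 | 2,3,4-trimethoxy-6-(2,4,6-trimethoxyphenoxy)phenyl formate (not isolated) | COc1cc(OC)c(Oc2cc(OC)c(OC)c(OC)c2OC=O)c(OC)c1 | intermediate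
7 | 2,3,4-trimethoxy-6-(2,4,6-trimethoxyphenoxy)phenol (A–B phenol) | COc1cc(OC)c(Oc2cc(OC)c(OC)c(OC)c2O)c(OC)c1 | intermediate
8 | 4-bromo-2,6-dimethoxybenzaldehyde | COc1cc(Br)cc(OC)c1C=O | starting material
9 | 2,6-dimethoxy-4-[2,3,4-trimethoxy-6-(2,4,6-trimethoxyphenoxy)phenoxy]benzaldehyde (A–B–C aldehyde) | COc1cc(OC)c(Oc2cc(OC)c(OC)c(OC)c2Oc2cc(OC)c(C=O)c(OC)c2)c(OC)c1 | intermediate
10 | formate ester of 11 (A–B–C aryl formate, not isolated) | COc1cc(OC)c(Oc2cc(OC)c(OC)c(OC)c2Oc2cc(OC)c(OC=O)c(OC)c2)c(OC)c1 | intermediate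
11 | 2,6-dimethoxy-4-[2,3,4-trimethoxy-6-(2,4,6-trimethoxyphenoxy)phenoxy]phenol (A–B–C phenol) | COc1cc(OC)c(Oc2cc(OC)c(OC)c(OC)c2Oc2cc(OC)c(O)c(OC)c2)c(OC)c1 | intermediate
12 | 6-{2,6-dimethoxy-4-[2,3,4-trimethoxy-6-(2,4,6-trimethoxyphenoxy)phenoxy]phenoxy}-2,3,4-trimethoxybenzaldehyde (A–B–C–D aldehyde) | COc1cc(OC)c(Oc2cc(OC)c(OC)c(OC)c2Oc2cc(OC)c(Oc3cc(OC)c(OC)c(OC)c3C=O)c(OC)c2)c(OC)c1 | intermediate
13 | formate ester of 14 (A–B–C–D aryl formate, not isolated) | COc1cc(OC)c(Oc2cc(OC)c(OC)c(OC)c2Oc2cc(OC)c(Oc3cc(OC)c(OC)c(OC)c3OC=O)c(OC)c2)c(OC)c1 | intermediate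
14 | 6-{2,6-dimethoxy-4-[2,3,4-trimethoxy-6-(2,4,6-trimethoxyphenoxy)phenoxy]phenoxy}-2,3,4-trimethoxyphenol (A–B–C–D phenol, OH on ring D C2) | COc1cc(OC)c(Oc2cc(OC)c(OC)c(OC)c2Oc2cc(OC)c(Oc3cc(OC)c(OC)c(OC)c3O)c(OC)c2)c(OC)c1 | intermediate
15 | trichloroethylene | ClC=C(Cl)Cl | starting material
16 | dichloroacetylene (not isolated) | ClC#CCl | intermediate
17 | (E)-1,2-dichlorovinyl ether of 14 | COc1cc(OC)c(Oc2cc(OC)c(OC)c(OC)c2Oc2cc(OC)c(Oc3cc(OC)c(OC)c(OC)c3O/C(Cl)=C\Cl)c(OC)c2)c(OC)c1 | intermediate
18 | chloroethynyl ether of 14 (not isolated) | COc1cc(OC)c(Oc2cc(OC)c(OC)c(OC)c2Oc2cc(OC)c(Oc3cc(OC)c(OC)c(OC)c3OC#CCl)c(OC)c2)c(OC)c1 | intermediate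
19 | lithium acetylide of the ethynyl ether of 14 (not isolated) | COc1cc(OC)c(Oc2cc(OC)c(OC)c(OC)c2Oc2cc(OC)c(Oc3cc(OC)c(OC)c(OC)c3OC#C[Li])c(OC)c2)c(OC)c1 | intermediate
20 | ethynyl ether of 14 (aryl ynol ether, ring D C2–O–C≡CH) | COc1cc(OC)c(Oc2cc(OC)c(OC)c(OC)c2Oc2cc(OC)c(Oc3cc(OC)c(OC)c(OC)c3OC#C)c(OC)c2)c(OC)c1 | intermediate
21 | methoxyacetyl chloride | COCC(Cl)=O | starting material
22 | ethoxyacetylene | CCOC#C | starting material
23 | methoxyketene (not isolated) | COC=C=O | intermediate
24 | racemic 3-ethoxy-4-methoxycyclobut-2-en-1-one | CCOC1=CC(=O)C1OC | intermediate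
25 | (Z)-3-ethoxy-4-methoxybuta-1,3-dien-1-one (vinylketene, not isolated) | O=C=C/C(OCC)=C/OC | intermediate
26 | racemic 3-(aryloxy)-4-[(Z)-1-ethoxy-2-methoxyvinyl]cyclobut-2-en-1-one, aryloxy = residue of 14 (not isolated) | COc1cc(OC)c(Oc2cc(OC)c(OC)c(OC)c2Oc2cc(OC)c(Oc3cc(OC)c(OC)c(OC)c3OC4=CC(=O)C4/C(OCC)=C/OC)c(OC)c2)c(OC)c1 | intermediate
27 | (3E,5Z)-3-(aryloxy)-5-ethoxy-6-methoxyhexa-1,3,5-trien-1-one, aryloxy = residue of 14 (dienylketene, not isolated) | COc1cc(OC)c(Oc2cc(OC)c(OC)c(OC)c2Oc2cc(OC)c(Oc3cc(OC)c(OC)c(OC)c3O/C(C=C=O)=C/C(OCC)=C/OC)c(OC)c2)c(OC)c1 | intermediate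
28 | racemic 3-(aryloxy)-5-ethoxy-6-methoxycyclohexa-2,4-dien-1-one, aryloxy = residue of 14 (not isolated) | COc1cc(OC)c(Oc2cc(OC)c(OC)c(OC)c2Oc2cc(OC)c(Oc3cc(OC)c(OC)c(OC)c3OC4=CC(=O)C(OC)C(OCC)=C4)c(OC)c2)c(OC)c1 | intermediate
29 | 3-ethoxy-2-methoxy-5-(aryloxy)phenol, aryloxy = residue of 14 (pentamer; ring E C3–OH, C4–OMe, C5–OEt) | COc1cc(OC)c(Oc2cc(OC)c(OC)c(OC)c2Oc2cc(OC)c(Oc3cc(OC)c(OC)c(OC)c3Oc3cc(O)c(OC)c(OCC)c3)c(OC)c2)c(OC)c1 | intermediate
30 | CNP0273977.0 | Oc1cc(O)c(Oc2cc(O)c(O)c(O)c2Oc2cc(O)c(Oc3cc(O)c(O)c(O)c3Oc3cc(O)c(O)c(O)c3)c(O)c2)c(O)c1 | target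

**Count and risks**

Total step count: 12. Longest linear sequence: 11 steps (steps 1 to 9, 11 and 12); step 10 is a one-step side branch.

Step 11. The ynol ether may oligomerise on heating before it meets the vinylketene, the ketene may dimerise or acylate the product phenol, or the (2+2) adduct may stall before the second ring opening. The fallback attaches ring E as a preformed arene with the known chemistry of steps 4 and 5. It sets out from phenol 14, whose crowded phenoxide is coupled with the unhindered bromide 8 (CuI, picolinic acid, K3PO4, DMSO, 90 °C) to give the pentamer aldehyde F1. Baeyer–Villiger oxidation with mCPBA then leads through the pentamer aryl formate F2, cleaved by acidic methanol, to the pentamer phenol F3 (ring E 4-hydroxy-3,5-dimethoxy). BBr3 under the conditions of step 12 removes the thirteen methyl groups of F3, and the route is rejoined at the target 30.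

Step 6 (the same concern applies to step 2). Copper-mediated C–O bond formation between a di-ortho-methoxy phenoxide and an ortho-substituted bromide may be slower than protodebromination of 3 or oxidation of the electron-rich phenoxide. The fallback is a metal-free nucleophilic aromatic substitution on a fluoride. Purchased 5-fluoro-1,2,3-trimethoxybenzene F4 is formylated as in step 1, through the fluoro α-chloro ether F5, to 6-fluoro-2,3,4-trimethoxybenzaldehyde F6. Phenol 11 and F6 with Cs2CO3 in DMSO at about 110 °C should give aldehyde 12, where the route is rejoined. The ortho formyl group stabilises the anionic adduct, and the methoxy group para to fluorine is twisted out of conjugation by its two neighbours.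

Step 12. Ether cleavage may stop before the last of the thirteen alkyl groups is gone, and the pyrogallol-type rings of the free polyphenol may oxidise in air during isolation. The fallback sets out from 29 and changes the isolation to derivatise, purify and release. After the BBr3 treatment and removal of volatiles, the crude polyphenol is acetylated (Ac2O, pyridine, DMAP cat.) to the tetradecaacetate F7, which is stable on silica and separable from under-dealkylated material. Deacetylation with NaOMe (cat.) in degassed MeOH, neutralised with an acidic resin, returns to the target 30.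

**Further compounds**

F1 | step 11 | 4-(aryloxy)-2,6-dimethoxybenzaldehyde, aryloxy = residue of 14 (pentamer aldehyde) | COc1cc(OC)c(Oc2cc(OC)c(OC)c(OC)c2Oc2cc(OC)c(Oc3cc(OC)c(OC)c(OC)c3Oc3cc(OC)c(C=O)c(OC)c3)c(OC)c2)c(OC)c1
F2 | step 11 | formate ester of F3 (pentamer aryl formate) | COc1cc(OC)c(Oc2cc(OC)c(OC)c(OC)c2Oc2cc(OC)c(Oc3cc(OC)c(OC)c(OC)c3Oc3cc(OC)c(OC=O)c(OC)c3)c(OC)c2)c(OC)c1
F3 | step 11 | 4-(aryloxy)-2,6-dimethoxyphenol, aryloxy = residue of 14 (pentamer phenol, thirteen methyl ethers) | COc1cc(OC)c(Oc2cc(OC)c(OC)c(OC)c2Oc2cc(OC)c(Oc3cc(OC)c(OC)c(OC)c3Oc3cc(OC)c(O)c(OC)c3)c(OC)c2)c(OC)c1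
F4 | step 6 | 5-fluoro-1,2,3-trimethoxybenzene | COc1cc(F)cc(OC)c1OC
F5 | step 6 | 1-[chloro(methoxy)methyl]-2-fluoro-4,5,6-trimethoxybenzene (fluoro α-chloro ether) | COC(Cl)c1c(F)cc(OC)c(OC)c1OC
F6 | step 6 | 6-fluoro-2,3,4-trimethoxybenzaldehyde | O=Cc1c(F)cc(OC)c(OC)c1OC
F7 | step 12 | tetradecaacetate of 30 | CC(=O)Oc1cc(OC(C)=O)c(Oc2cc(OC(C)=O)c(OC(C)=O)c(OC(C)=O)c2Oc2cc(OC(C)=O)c(Oc3cc(OC(C)=O)c(OC(C)=O)c(OC(C)=O)c3Oc3cc(OC(C)=O)c(OC(C)=O)c(OC(C)=O)c3)c(OC(C)=O)c2)c(OC(C)=O)c1
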